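**Retrosynthetic overview**
1. Target ⇐ Z-pulvinone methyl ether with two MOM ethers, by one-pot O-demethylation and MOM removal.
2. Z-benzylidene ⇐ Mizoroki–Heck arylation of a 3-aryl-4-methoxy-5-methylidene tetronate with (3R)-6-bromo-2,2-dimethylchroman-3-ol.
3. Tetronate ring ⇐ oxidative four-to-five ring expansion (1,2-acyl shift from carbon to oxygen) of a 4-hydroxy-4-(silylmethyl)cyclobutenone; this is the key step.
4. Cyclobutenone ⇐ squaric acid as linchpin: dimethyl squarate plus an aryllithium from hydroquinone (dibromination, MOM, prenylation), then Me3SiCH2MgCl.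
5. Chromanol ⇐ 4-bromophenol + 3-methylbut-2-enal (chromene ring formed first), Jacobsen epoxidation (sets the only stereocentre), benzylic hydride opening. Ring order: chromane pyran ring, then cyclobutenone-to-furanone expansion.

Assumption: the SMILES is read as (R) at the chromanol carbon and (Z) at the benzylidene; Ar = 2,5-bis(methoxymethoxy)-4-(3-methylbut-2-en-1-yl)phenyl, MOM = methoxymethyl.

**Step 1**
Reactants: 1 squaric acid (3,4-dihydroxycyclobut-3-ene-1,2-dione)
Product: 2 dimethyl squarate (3,4-dimethoxycyclobut-3-ene-1,2-dione)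
Conditions: HC(OMe)3, MeOH, reflux, 24 h
Reagents that add atoms: trimethyl orthoformate, COC(OC)OC; methanol, CO
Why: Orthoester-driven esterification of the vinylogous diacid, the orthoformate removing water so that the diester forms cleanly.

**Step 2**
Reactants: 3 hydroquinone (benzene-1,4-diol)
Product: 4 2,5-dibromobenzene-1,4-diol
Conditions: Br2 (2.05 equiv), AcOH, rt
Reagents that add atoms: bromine, BrBr
Why: Electrophilic aromatic bromination ortho to each hydroxyl, the second bromine entering para to the first, and the 2,5-isomer crystallises from acetic acid.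

**Step 3**
Reactants: 4 2,5-dibromobenzene-1,4-diol
Product: 5 1,4-dibromo-2,5-bis(methoxymethoxy)benzene
Conditions: MOMCl (2.5 equiv), i-Pr2NEt (3 equiv), CH2Cl2, 0 °C to rt
Reagents that add atoms: chloromethyl methyl ether, COCCl
Why: O-alkylation (MOM protection) of both acidic phenols gives ethers that survive organolithium and Grignard reagents and stabilise the ortho-lithio species used next.

**Step 4**
Reactants: 5 1,4-dibromo-2,5-bis(methoxymethoxy)benzene; 6 prenyl bromide (1-bromo-3-methylbut-2-ene)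
Product: 8 1-bromo-2,5-bis(methoxymethoxy)-4-(3-methylbut-2-en-1-yl)benzene, via aryllithium 7 (not isolated)
Conditions: n-BuLi (1.0 equiv), THF, −78 °C; then CuBr·SMe2 (10 mol %), 6, −78 to 0 °C
Reagents that add atoms: none
Why: Selective mono bromine–lithium exchange followed by copper-catalysed SN2 allylation at the unhindered terminus of prenyl bromide gives the linear prenyl arene and keeps the second bromide for step 5.

**Step 5**
Reactants: 8 1-bromo-2,5-bis(methoxymethoxy)-4-(3-methylbut-2-en-1-yl)benzene; 2 dimethyl squarate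
Product: 11 3-Ar-4-methoxycyclobut-3-ene-1,2-dione, via aryllithium 9 (not isolated), via lithium alkoxide adduct 10 (not isolated)
Conditions: n-BuLi (1.05 equiv), THF, −78 °C; cannulate into 2 (1.1 equiv), THF, −78 °C; then (CF3CO)2O, −78 to 0 °C; aq. NaHCO3
Reagents that add atoms: none
Why: Bromine–lithium exchange, 1,2-addition of the aryllithium to one squarate carbonyl and trifluoroacetic anhydride-induced ionisation with 1,3-carbonyl transposition and loss of methanol, which is the standard squarate-to-arylcyclobutenedione sequence.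

**Step 6**
Reactants: 11 3-Ar-4-methoxycyclobut-3-ene-1,2-dione
Product: 12 2-Ar-4-hydroxy-3-methoxy-4-[(trimethylsilyl)methyl]cyclobut-2-en-1-one (racemic)
Conditions: Me3SiCH2MgCl (1.2 equiv), THF, −78 °C; pH 7 buffer
Reagents that add atoms: (trimethylsilyl)methylmagnesium chloride, C[Si](C)(C)C[Mg]Cl
Why: Grignard 1,2-addition to the more electrophilic carbonyl (the one next to C–OMe, the other being a vinylogous ester) gives the β-hydroxysilane as a racemate whose carbinol centre is destroyed in step 7.

**Step 7**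
Reactants: 12 2-Ar-4-hydroxy-3-methoxy-4-[(trimethylsilyl)methyl]cyclobut-2-en-1-one
Product: 14 3-Ar-4-methoxy-5-methylidenefuran-2(5H)-one, via acetoxy lactone 13 (not isolated)
Conditions: Pb(OAc)4 (1.1 equiv), NaHCO3, CH2Cl2, 0 °C to rt
Reagents that add atoms: none
Why: Proposed new method: silicon-terminated oxidative ring expansion, in which Pb(OAc)4 turns the tertiary α-ketol into a lead alkoxide that fragments at the strained C4–C1 acyl bond, the acyl carbon is recaptured by the former carbinol oxygen (net 1,2-acyl shift from carbon to oxygen, four- to five-membered ring) to give the C5 oxocarbenium ion and its acetate 13, and because this cation is β to silicon it collapses by loss of the Me3Si group to acetate, so the exocyclic C=C is placed regiospecifically without base; closest known reaction type: Pb(OAc)4 ring expansion of 4-hydroxycyclobutenones to 5-acetoxy-2(5H)-furanones combined with Peterson-type β-silyl elimination.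

**Step 8**
Reactants: 15 4-bromophenol; 16 3-methylbut-2-enal
Product: 17 6-bromo-2,2-dimethyl-2H-chromene
Conditions: PhB(OH)2 (1.0 equiv), AcOH, toluene, reflux (Dean–Stark)
Reagents that add atoms: none
Why: Phenylboronic acid-templated ortho-condensation of the phenol with the enal gives an ortho-quinone methide that closes by oxa-6π electrocyclisation (boronic acid-mediated chromene annulation).

**Step 9**
Reactants: 17 6-bromo-2,2-dimethyl-2H-chromene
Product: 18 (3R,4R)-6-bromo-3,4-epoxy-2,2-dimethylchromane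
Conditions: (R,R)-N,N′-bis(3,5-di-tert-butylsalicylidene)cyclohexane-1,2-diaminomanganese chloride (3 mol %), 4-phenylpyridine N-oxide (20 mol %), aq. NaOCl (pH 11.3), CH2Cl2, 0 °C
Reagents that add atoms: sodium hypochlorite, [Na+].[O-]Cl
Why: Jacobsen epoxidation, for which cis-styrenyl 2,2-dimethylchromenes are ideal substrates (typically ≥94% ee), and the (R,R)-catalyst delivers oxygen to the face that gives the (3R,4R)-epoxide, which fixes the later carbinol carbon as R.

**Step 10**
Reactants: 18 (3R,4R)-6-bromo-3,4-epoxy-2,2-dimethylchromane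
Product: 19 (3R)-6-bromo-2,2-dimethylchroman-3-ol
Conditions: LiAlH4 (1.0 equiv), THF, 0 °C; H2O/NaOH work-up
Reagents that add atoms: none
Why: SN2 hydride opening of the epoxide at the benzylic, less hindered C4 (C3 is flanked by the gem-dimethyl carbon) leaves the C3–O bond untouched, so the (3R)-alcohol forms with retention while the aryl bromide survives at 0 °C.

**Step 11**
Reactants: 14 3-Ar-4-methoxy-5-methylidenefuran-2(5H)-one; 19 (3R)-6-bromo-2,2-dimethylchroman-3-ol
Product: 20 (5Z)-3-Ar-5-{[(3R)-3-hydroxy-2,2-dimethylchroman-6-yl]methylidene}-4-methoxyfuran-2(5H)-one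
Conditions: Pd(OAc)2 (5 mol %), P(t-Bu)3·HBF4 (10 mol %), Cy2NMe (1.5 equiv), 1,4-dioxane, 80 °C
Reagents that add atoms: none
Why: Mizoroki–Heck reaction in which the arylpalladium bromide formed from zerovalent palladium inserts into the unhindered 1,1-disubstituted exocyclic alkene with aryl at the terminal carbon, and the only possible β-hydride elimination gives the conjugated benzylidene as the favoured Z isomer (aryl syn to the ring oxygen, away from the 4-methoxy group), with the prenyl alkene and the carbinol centre untouched.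

**Step 12**
Reactants: 20 (5Z)-3-Ar-5-{[(3R)-3-hydroxy-2,2-dimethylchroman-6-yl]methylidene}-4-methoxyfuran-2(5H)-one
Product: 22 (5Z)-3-[2,5-dihydroxy-4-(3-methylbut-2-en-1-yl)phenyl]-4-hydroxy-5-{[(3R)-3-hydroxy-2,2-dimethyl-3,4-dihydro-2H-chromen-6-yl]methylidene}furan-2(5H)-one, via lithium tetronate 21 (not isolated)
Conditions: LiCl (5 equiv), DMF, 90 °C; then 3 M HCl, MeOH (degassed), 40 °C
Reagents that add atoms: none
Why: Chloride SN2 dealkylation of the vinylogous methyl ester (the tetronate is an excellent leaving group) followed by mild acid-catalysed acetal exchange of both MOM ethers into methanol, conditions too mild to cyclise the ortho-prenylphenol or disturb the C3 carbinol or the Z-alkene.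

**Compound list**
1 | squaric acid (3,4-dihydroxycyclobut-3-ene-1,2-dione) | OC1=C(O)C(=O)C1=O | starting material
2 | dimethyl squarate (3,4-dimethoxycyclobut-3-ene-1,2-dione) | COC1=C(OC)C(=O)C1=O | intermediate
3 | hydroquinone (benzene-1,4-diol) | Oc1ccc(O)cc1 | starting material
4 | 2,5-dibromobenzene-1,4-diol | Oc1cc(Br)c(O)cc1Br | intermediate
5 | 1,4-dibromo-2,5-bis(methoxymethoxy)benzene | COCOc1cc(Br)c(OCOC)cc1Br | intermediate
6 | prenyl bromide (1-bromo-3-methylbut-2-ene) | CC(C)=CCBr | starting material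
7 | [4-bromo-2,5-bis(methoxymethoxy)phenyl]lithium | COCOc1cc(Br)c(OCOC)cc1[Li] | intermediate
8 | 1-bromo-2,5-bis(methoxymethoxy)-4-(3-methylbut-2-en-1-yl)benzene | COCOc1cc(Br)c(OCOC)cc1CC=C(C)C | intermediate
9 | [2,5-bis(methoxymethoxy)-4-(3-methylbut-2-en-1-yl)phenyl]lithium | COCOc1cc([Li])c(OCOC)cc1CC=C(C)C | intermediate
10 | lithium 1-Ar-2,3-dimethoxy-4-oxocyclobut-2-en-1-olate (racemic) | COC1=C(OC)C(O[Li])(c2cc(OCOC)c(CC=C(C)C)cc2OCOC)C1=O | intermediate
11 | 3-[2,5-bis(methoxymethoxy)-4-(3-methylbut-2-en-1-yl)phenyl]-4-methoxycyclobut-3-ene-1,2-dione | COC1=C(c2cc(OCOC)c(CC=C(C)C)cc2OCOC)C(=O)C1=O | intermediate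
12 | 2-Ar-4-hydroxy-3-methoxy-4-[(trimethylsilyl)methyl]cyclobut-2-en-1-one (racemic) | COC1=C(c2cc(OCOC)c(CC=C(C)C)cc2OCOC)C(=O)C1(O)C[Si](C)(C)C | intermediate
13 | 5-acetoxy-3-Ar-4-methoxy-5-[(trimethylsilyl)methyl]furan-2(5H)-one (racemic) | COC1=C(c2cc(OCOC)c(CC=C(C)C)cc2OCOC)C(=O)OC1(OC(C)=O)C[Si](C)(C)C | intermediate
14 | 3-[2,5-bis(methoxymethoxy)-4-(3-methylbut-2-en-1-yl)phenyl]-4-methoxy-5-methylidenefuran-2(5H)-one | COC1=C(c2cc(OCOC)c(CC=C(C)C)cc2OCOC)C(=O)OC1=C | intermediate
15 | 4-bromophenol | Oc1ccc(Br)cc1 | starting material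
16 | 3-methylbut-2-enal | CC(C)=CC=O | starting material
17 | 6-bromo-2,2-dimethyl-2H-chromene | CC1(C)C=Cc2cc(Br)ccc2O1 | intermediate
18 | (3R,4R)-6-bromo-3,4-epoxy-2,2-dimethylchromane | Brc1ccc2c(c1)[C@H]3O[C@H]3C(C)(C)O2 | intermediate
19 | (3R)-6-bromo-2,2-dimethylchroman-3-ol | Brc1ccc2c(c1)C[C@@H](O)C(C)(C)O2 | intermediate
20 | (5Z)-3-[2,5-bis(methoxymethoxy)-4-(3-methylbut-2-en-1-yl)phenyl]-5-{[(3R)-3-hydroxy-2,2-dimethylchroman-6-yl]methylidene}-4-methoxyfuran-2(5H)-one | CC(C)=CCc1cc(OCOC)c(C2=C(OC)/C(=C/c3ccc4c(c3)C[C@@H](O)C(C)(C)O4)OC2=O)cc1OCOC | intermediate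
21 | lithium tetronate of the 4-O-demethylated bis-MOM compound (lithium salt at the 4-oxygen of 20 after loss of methyl) | CC(C)=CCc1cc(OCOC)c(C2=C(O[Li])/C(=C/c3ccc4c(c3)C[C@@H](O)C(C)(C)O4)OC2=O)cc1OCOC | intermediate
22 | (5Z)-3-[2,5-dihydroxy-4-(3-methylbut-2-en-1-yl)phenyl]-4-hydroxy-5-{[(3R)-3-hydroxy-2,2-dimethyl-3,4-dihydro-2H-chromen-6-yl]methylidene}furan-2(5H)-one | CC(C)=CCc1cc(O)c(C2=C(O)/C(=C/c3ccc4c(c3)C[C@@H](O)C(C)(C)O4)OC2=O)cc1O | target

**Step count and risks**

Total step count: 12. Longest linear sequence: 8 steps (3 → 4 → 5 → 8 → 11 → 12 → 14 → 20 → 22; steps 2, 3, 4, 5, 6, 7, 11, 12).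

Steps most likely to fail:

Step 7 (the proposed new ring expansion). The risk is Peterson elimination of 12, or acetate 13 failing to lose the silyl group. The fallback uses only known chemistry, sets out from 11 and comes back at 14. MeMgBr adds to the reactive ketone of 11 to give the methyl carbinol F1. Pb(OAc)4 then effects the known acetate-terminated ring expansion to the 5-acetoxy-5-methyl lactone F2. DBU eliminates acetic acid from F2 to give 14.

Step 11 (Heck arylation of the sensitive enol lactone with an electron-rich bromide). The fallback makes the aryl–CH2 bond before the ring expansion, sets out from 19 and 11 and comes back at 20. Compound 19 is silylated (TBSOTf, 2,6-lutidine) to the silyl ether F4. Palladium-catalysed Suzuki coupling of F4 with CH2(Bpin)2 (Pd[P(t-Bu)3]2, KOH) gives the benzylboronate F5. s-BuLi converts F5 into the lithium boronate complex F6, which transfers its benzyl group to the reactive ketone of 11 to give the benzyl carbinol F7. Pb(OAc)4 converts F7 directly into the Z-benzylidene tetronate F8, the elimination being driven by conjugation. TBAF removes the silyl group from F8 to give 20.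

Step 8 (one-step chromene annulation on a non-activated phenol, often low-yielding). The fallback sets out from 15 and comes back at 17. O-Alkylation of 15 with 3-chloro-3-methylbut-1-yne (K2CO3, KI, CuCl2 cat., acetone) gives the aryl 1,1-dimethylpropargyl ether F3. Heating F3 in N,N-diethylaniline at 190 °C gives 17 by propargyl Claisen rearrangement, 1,5-hydrogen shift and 6π-electrocyclisation.

**Further compounds**
F1 | step 7 | 2-Ar-4-hydroxy-3-methoxy-4-methylcyclobut-2-en-1-one (racemic) | COC1=C(c2cc(OCOC)c(CC=C(C)C)cc2OCOC)C(=O)C1(C)O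
F2 | step 7 | 5-acetoxy-3-Ar-4-methoxy-5-methylfuran-2(5H)-one (racemic) | COC1=C(c2cc(OCOC)c(CC=C(C)C)cc2OCOC)C(=O)OC1(C)OC(C)=O
F3 | step 8 | 1-bromo-4-[(2-methylbut-3-yn-2-yl)oxy]benzene | C#CC(C)(C)Oc1ccc(Br)cc1
F4 | step 11 | (3R)-6-bromo-3-[(tert-butyldimethylsilyl)oxy]-2,2-dimethylchromane | Brc1ccc2c(c1)C[C@@H](O[Si](C)(C)C(C)(C)C)C(C)(C)O2
F5 | step 11 | 2-{[(3R)-3-[(tert-butyldimethylsilyl)oxy]-2,2-dimethylchroman-6-yl]methyl}-4,4,5,5-tetramethyl-1,3,2-dioxaborolane | CC1(C)OB(Cc2ccc3c(c2)C[C@@H](O[Si](C)(C)C(C)(C)C)C(C)(C)O3)OC1(C)C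
F6 | step 11 | lithium sec-butyl boronate complex of F5 | [Li+].CCC(C)[B-]1(Cc2ccc3c(c2)C[C@@H](O[Si](C)(C)C(C)(C)C)C(C)(C)O3)OC(C)(C)C(C)(C)O1
F7 | step 11 | 2-Ar-4-hydroxy-3-methoxy-4-{[(3R)-3-[(tert-butyldimethylsilyl)oxy]-2,2-dimethylchroman-6-yl]methyl}cyclobut-2-en-1-one (mixture at the carbinol carbon) | COC1=C(c2cc(OCOC)c(CC=C(C)C)cc2OCOC)C(=O)C1(O)Cc1ccc2c(c1)C[C@@H](O[Si](C)(C)C(C)(C)C)C(C)(C)O2
F8 | step 11 | tert-butyldimethylsilyl ether of 20 at the chromanol oxygen | CC(C)=CCc1cc(OCOC)c(C2=C(OC)/C(=C/c3ccc4c(c3)C[C@@H](O[Si](C)(C)C(C)(C)C)C(C)(C)O4)OC2=O)cc1OCOC
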